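**Retrosynthetic overview**

- The target comes from its 7-silyl ether, and that from the (2R,4S)-flavan-4-ol; C4 is oxidised and the phenol unmasked last, both without base.
- Feature: in ring C the O1–C8a bond is an aryl–oxygen bond. Cutting it (C8a–Br on ring A plus the C2 hydroxyl) leaves the C2–O bond of the stereogenic carbinol intact, and with C4 kept as a carbinol there is no carbonyl through which ring C could open by retro-aldol or retro-oxa-Michael paths.
- The syn-1,3-diol comes from a β-hydroxy ketone (C2–C3 bond by an enantioselective boron aldol, C4 by chelation-controlled reduction), made from the ring A bromo methyl ketone and the ring B/D aldehyde.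
- The ring B/D aldehyde comes from 4-hydroxybenzaldehyde by ortho C-prenylation, then O-propargylation and a Claisen/oxa-6π cascade that closes ring D.
- Ring order: rings A and B are bought as arenes, ring D is closed in step 3, ring C in step 7.

Key step: step 7

Remark: the labels O1, C2, C3, C4, C4a and C8a are those of the flavanone and are also used for the corresponding atoms of open-chain precursors. Ring A is the 7-oxygenated benzo ring, ring B the 2-aryl ring, ring C the pyranone and ring D the dimethylpyran fused to ring B.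

Assumption: methyl ketone enol borinates carrying the ligands of (+)-Ipc2BCl are taken to add to the Si face of aldehydes, so the antipodal (−)-Ipc2BCl is used for the Re-face addition needed here.

**Step 1**
Reactants: 1 4-hydroxybenzaldehyde; 2 prenyl bromide
Product: 3 4-hydroxy-3-(3-methylbut-2-en-1-yl)benzaldehyde
Conditions: KOH (10% aq), rt
Reagents that add atoms: none
Why: Phenoxide C-alkylation: in water the oxygen of the ambident phenoxide is shielded by hydrogen bonding, so prenyl bromide is attacked by the ring carbon ortho to oxygen (para is blocked by the formyl group), a known if modest-yielding direct ortho-prenylation from which the O-prenyl ether and doubly prenylated material are separated.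

**Step 2**
Reactants: 3 4-hydroxy-3-(3-methylbut-2-en-1-yl)benzaldehyde; 4 2-methylbut-3-yn-2-ol
Product: 6 4-[(2-methylbut-3-yn-2-yl)oxy]-3-(3-methylbut-2-en-1-yl)benzaldehyde, via 2-methylbut-3-yn-2-yl trifluoroacetate 5 (not isolated)
Conditions: 4, (CF3CO)2O, DBU, MeCN, 0 °C; then 3, DBU, CuCl2·2H2O (cat.), MeCN, 0 °C to rt
Reagents that add atoms: none
Why: Copper-catalysed propargylic etherification (Godfrey conditions): trifluoroacetate 5 ionises through a copper acetylide to an electrophile that the DBU phenoxide of 3 captures at the tertiary carbon, giving the hindered aryl 1,1-dimethylpropargyl ether that direct SN2 alkylation cannot give.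

**Step 3**
Reactants: 6 4-[(2-methylbut-3-yn-2-yl)oxy]-3-(3-methylbut-2-en-1-yl)benzaldehyde
Product: 9 2,2-dimethyl-8-(3-methylbut-2-en-1-yl)-2H-chromene-6-carbaldehyde, via ortho-allenylphenol 7 (not isolated), via ortho-quinone methide 8 (not isolated)
Conditions: N,N-diethylaniline, 160 °C
Reagents that add atoms: none
Why: Thermal aryl propargyl ether Claisen rearrangement to the free ortho carbon gives, after enolisation, allenylphenol 7; a 1,5-hydrogen shift turns it into (Z)-ortho-quinone methide 8, and oxa-6π electrocyclisation closes ring D as the 2,2-dimethyl-2H-chromene, while rearrangement towards the prenylated ortho carbon is reversible and unproductive.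

**Step 4**
Reactants: 10 1-(2-bromo-4-hydroxyphenyl)ethanone
Product: 11 1-[2-bromo-4-(triisopropylsilyloxy)phenyl]ethanone
Conditions: TIPSCl, imidazole, DMF, rt
Reagents that add atoms: triisopropylsilyl chloride (TIPSCl), CC(C)[Si](Cl)(C(C)C)C(C)C
Why: Standard silylation of a phenol; the bulky triisopropylsilyl ether is chosen because it should withstand the boron enolate, borohydride and carbonate steps and leave at the end with buffered fluoride.

**Step 5**
Reactants: 11 1-[2-bromo-4-(triisopropylsilyloxy)phenyl]ethanone; 9 2,2-dimethyl-8-(3-methylbut-2-en-1-yl)-2H-chromene-6-carbaldehyde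
Product: 14 (3R)-1-[2-bromo-4-(triisopropylsilyloxy)phenyl]-3-[2,2-dimethyl-8-(3-methylbut-2-en-1-yl)-2H-chromen-6-yl]-3-hydroxypropan-1-one, via enol diisopinocampheylborinate 12 (not isolated), via boron aldolate 13 (not isolated)
Conditions: (−)-Ipc2BCl, Et3N, Et2O, 0 °C; then 9, −78 to −20 °C; then pH 7 buffer, MeOH, H2O2, 0 °C
Reagents that add atoms: none
Why: Paterson-type boron aldol reaction of a methyl ketone: (−)-Ipc2BCl (from (+)-α-pinene) and Et3N give enol borinate 12, which adds to aldehyde 9 through a cyclic boron-bound transition state in which the isopinocampheyl ligands should steer the enolate to the Re face of the aldehyde and so set the carbinol carbon (the later C2) as R, before oxidative work-up cleaves boron aldolate 13.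

**Step 6**
Reactants: 14 (3R)-1-[2-bromo-4-(triisopropylsilyloxy)phenyl]-3-[2,2-dimethyl-8-(3-methylbut-2-en-1-yl)-2H-chromen-6-yl]-3-hydroxypropan-1-one
Product: 15 (1S,3R)-1-[2-bromo-4-(triisopropylsilyloxy)phenyl]-3-[2,2-dimethyl-8-(3-methylbut-2-en-1-yl)-2H-chromen-6-yl]propane-1,3-diol (syn)
Conditions: Et2BOMe, THF/MeOH (4:1), −78 °C; NaBH4, −78 °C; AcOH quench, MeOH co-evaporation
Reagents that add atoms: none
Why: Narasaka–Prasad reduction: Et2BOMe ties the hydroxyl and the ketone into a six-membered boron chelate and borohydride attacks its half-chair from the axial direction, which should give the syn-1,3-diol and set C1 (the later C4) as S under control of the existing carbinol.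

**Step 7**
Reactants: 15 (1S,3R)-1-[2-bromo-4-(triisopropylsilyloxy)phenyl]-3-[2,2-dimethyl-8-(3-methylbut-2-en-1-yl)-2H-chromen-6-yl]propane-1,3-diol
Product: 16 (2R,4S)-2-[2,2-dimethyl-8-(3-methylbut-2-en-1-yl)-2H-chromen-6-yl]-7-(triisopropylsilyloxy)-3,4-dihydro-2H-chromen-4-ol (2,4-trans flavan-4-ol)
Conditions: CuI (10 mol %), 3,4,7,8-tetramethyl-1,10-phenanthroline (20 mol %), Cs2CO3, toluene (0.02 M), 110 °C, Ar
Reagents that add atoms: none
Why: The phenanthroline-bound monovalent copper alkoxide formed from the C2 hydroxyl and Cs2CO3 activates the neighbouring C8a–Br bond of ring A (oxidative addition to an aryl trivalent copper alkoxide or its concerted equivalent) and releases the aryl ether by C–O reductive elimination, an intramolecular Ullmann-type etherification of the kind known for chromans from 3-(2-bromoaryl)propan-1-ols. Ring C closes as a six-membered ring by attack of the side-chain oxygen on ring carbon C8a (exo with respect to the arene, through a seven-membered copper-containing ring), forming O1–C8a. No stereocentre is created: the C2–O and C4–O bonds are never broken, so the aldol centre becomes (2R) with retention, and the syn diol maps onto the 2,4-trans flavan-4-ol because oxygen is a ring atom at C2 but exocyclic at C4. The step needs chemoselection between two secondary benzylic hydroxyls, and ring size provides it, since arylation of the C4 hydroxyl would give a four-membered benzoxete. With C4 at the alcohol level there is no carbonyl for retro-aldol cleavage, dehydration to a chalcone or retro-oxa-Michael opening under the carbonate base; copper in place of palladium avoids beta-hydride loss from the benzylic alkoxides, and dilution suppresses intermolecular etherification.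

**Step 8**
Reactants: 16 (2R,4S)-2-[2,2-dimethyl-8-(3-methylbut-2-en-1-yl)-2H-chromen-6-yl]-7-(triisopropylsilyloxy)-3,4-dihydro-2H-chromen-4-ol
Product: 17 (2R)-2-[2,2-dimethyl-8-(3-methylbut-2-en-1-yl)-2H-chromen-6-yl]-7-(triisopropylsilyloxy)-2,3-dihydro-4H-chromen-4-one
Conditions: Dess–Martin periodinane, pyridine, CH2Cl2, 0 °C to rt
Reagents that add atoms: none
Why: Dess–Martin oxidation of the secondary benzylic C4 alcohol under pyridine-buffered, non-basic conditions, which should leave the C2 stereocentre, the chromene and prenyl olefins and the silyl ether untouched.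

**Step 9**
Reactants: 17 (2R)-2-[2,2-dimethyl-8-(3-methylbut-2-en-1-yl)-2H-chromen-6-yl]-7-(triisopropylsilyloxy)-2,3-dihydro-4H-chromen-4-one
Product: 18 (2R)-2-[2,2-dimethyl-8-(3-methylbut-2-en-1-yl)-2H-chromen-6-yl]-7-hydroxy-2,3-dihydro-4H-chromen-4-one (target)
Conditions: Bu4NF, AcOH (1:1), THF, 0 °C
Reagents that add atoms: none
Why: Fluoride-induced cleavage of the aryl silyl ether; acetic acid buffering keeps the medium from becoming basic, so that E1cB opening of ring C to the 2'-hydroxychalcone, the pathway by which flavanones racemise, should not set in.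

**Compound list**

1 | 4-hydroxybenzaldehyde | O=Cc1ccc(O)cc1 | starting material
2 | prenyl bromide (1-bromo-3-methylbut-2-ene) | CC(C)=CCBr | starting material
3 | 4-hydroxy-3-(3-methylbut-2-en-1-yl)benzaldehyde | CC(C)=CCc1cc(C=O)ccc1O | intermediate
4 | 2-methylbut-3-yn-2-ol | C#CC(C)(C)O | starting material
5 | 2-methylbut-3-yn-2-yl trifluoroacetate | C#CC(C)(C)OC(=O)C(F)(F)F | intermediate (not isolated)
6 | 4-[(2-methylbut-3-yn-2-yl)oxy]-3-(3-methylbut-2-en-1-yl)benzaldehyde | CC(C)=CCc1cc(C=O)ccc1OC(C)(C)C#C | intermediate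
7 | 4-hydroxy-3-(3-methylbuta-1,2-dien-1-yl)-5-(3-methylbut-2-en-1-yl)benzaldehyde | CC(C)=CCc1cc(C=O)cc(C=C=C(C)C)c1O | intermediate (not isolated)
8 | 3-[(Z)-3-methylbut-2-en-1-ylidene]-5-(3-methylbut-2-en-1-yl)-4-oxocyclohexa-1,5-diene-1-carbaldehyde | CC(C)=C/C=C1/C=C(C=O)C=C(CC=C(C)C)C1=O | intermediate (not isolated)
9 | 2,2-dimethyl-8-(3-methylbut-2-en-1-yl)-2H-chromene-6-carbaldehyde | CC(C)=CCc1cc(C=O)cc2c1OC(C)(C)C=C2 | intermediate
10 | 1-(2-bromo-4-hydroxyphenyl)ethanone | CC(=O)c1ccc(O)cc1Br | starting material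
11 | 1-[2-bromo-4-(triisopropylsilyloxy)phenyl]ethanone | CC(=O)c1ccc(O[Si](C(C)C)(C(C)C)C(C)C)cc1Br | intermediate
12 | enol diisopinocampheylborinate of 11 (Ipc groups from (+)-α-pinene) | C=C(OB([C@@H]1C[C@@H]2C[C@H]([C@H]1C)C2(C)C)[C@@H]1C[C@@H]2C[C@H]([C@H]1C)C2(C)C)c1ccc(O[Si](C(C)C)(C(C)C)C(C)C)cc1Br | intermediate (not isolated)
13 | O-diisopinocampheylboryl aldolate of 14 | CC(C)=CCc1cc([C@H](OB([C@@H]2C[C@@H]3C[C@H]([C@H]2C)C3(C)C)[C@@H]2C[C@@H]3C[C@H]([C@H]2C)C3(C)C)CC(=O)c2ccc(O[Si](C(C)C)(C(C)C)C(C)C)cc2Br)cc2c1OC(C)(C)C=C2 | intermediate (not isolated)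
14 | (3R)-1-[2-bromo-4-(triisopropylsilyloxy)phenyl]-3-[2,2-dimethyl-8-(3-methylbut-2-en-1-yl)-2H-chromen-6-yl]-3-hydroxypropan-1-one | CC(C)=CCc1cc([C@H](O)CC(=O)c2ccc(O[Si](C(C)C)(C(C)C)C(C)C)cc2Br)cc2c1OC(C)(C)C=C2 | intermediate
15 | (1S,3R)-1-[2-bromo-4-(triisopropylsilyloxy)phenyl]-3-[2,2-dimethyl-8-(3-methylbut-2-en-1-yl)-2H-chromen-6-yl]propane-1,3-diol | CC(C)=CCc1cc([C@H](O)C[C@H](O)c2ccc(O[Si](C(C)C)(C(C)C)C(C)C)cc2Br)cc2c1OC(C)(C)C=C2 | intermediate
16 | (2R,4S)-2-[2,2-dimethyl-8-(3-methylbut-2-en-1-yl)-2H-chromen-6-yl]-7-(triisopropylsilyloxy)-3,4-dihydro-2H-chromen-4-ol | CC(C)=CCc1cc([C@H]2C[C@H](O)c3ccc(O[Si](C(C)C)(C(C)C)C(C)C)cc3O2)cc2c1OC(C)(C)C=C2 | intermediate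
17 | (2R)-2-[2,2-dimethyl-8-(3-methylbut-2-en-1-yl)-2H-chromen-6-yl]-7-(triisopropylsilyloxy)-2,3-dihydro-4H-chromen-4-one | CC(C)=CCc1cc([C@H]2CC(=O)c3ccc(O[Si](C(C)C)(C(C)C)C(C)C)cc3O2)cc2c1OC(C)(C)C=C2 | intermediate
18 | (2R)-2-[2,2-dimethyl-8-(3-methylbut-2-en-1-yl)-2H-chromen-6-yl]-7-hydroxy-2,3-dihydro-4H-chromen-4-one | CC(C)=CCc1cc([C@H]2CC(=O)c3ccc(O)cc3O2)cc2c1OC(C)(C)C=C2 | target

**Step count**

Total: 9 steps. Longest linear sequence: 8 steps (steps 1, 2, 3, 5, 6, 7, 8, 9); step 4 is a one-step side branch.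

**Steps most likely to fail**

1. Step 7 (copper etherification). What may go wrong: transfer of the silyl group from the phenolic oxygen to a caesium alkoxide, trapping of copper by the 1,3-diolate, hydrodebromination of ring A, or intermolecular etherification. The fallback replaces stereoretentive ring closure by a resolution; it sets out from aldehyde 9 and returns at target 18. Aldehyde 9 is condensed (KOH, EtOH, rt; Claisen–Schmidt) with 1-[2-hydroxy-4-(methoxymethoxy)phenyl]ethanone F1, itself made from 2',4'-dihydroxyacetophenone with MOMCl and K2CO3 in acetone, to give the 2'-hydroxychalcone F2. NaOAc in refluxing EtOH closes ring C by oxa-Michael addition to the racemic 7-(methoxymethoxy)flavanone F3. Noyori transfer hydrogenation run as a kinetic resolution (RuCl(p-cymene)[(S,S)-TsDPEN], HCO2H/Et3N, EtOAc, stopped near half conversion) should reduce the (2S) enantiomer to the (2S,4S)-cis-flavan-4-ol F5 and leave the (2R)-flavanone F4. F4 is separated and freed from the methoxymethyl group with HCl in MeOH to give 18.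

2. Step 5 (boron aldol). What may go wrong: insufficient or inverted facial selectivity of the enol borinate towards the aromatic aldehyde, reduction of the aldehyde by unconsumed chloroborane, and E1cB dehydration of the electron-rich benzylic aldol during work-up or chromatography. The enantiomeric purity of 14 is to be checked by chiral HPLC and, if needed, raised by crystallisation of diol 15. The fallback sets the stereocentre by catalytic asymmetric reduction; it sets out from 11 and 9 and returns at 17. The lithium enolate of 11 (LDA, THF, −78 °C) adds to 9 to give the racemic aldol F6, and Dess–Martin periodinane oxidises it to the 1,3-diketone F7. Noyori transfer hydrogenation of this diaryl 1,3-diketone (RuCl(p-cymene)[(R,R)-TsDPEN], HCO2H/Et3N) should give the anti-(1R,3R)-diol F8 with both carbinols set by the catalyst. The copper conditions of step 7 close F8 to the (2R,4R)-cis-flavan-4-ol F9, and the oxidation of step 8 converts F9 into 17. The C4 configuration is erased there, so the anti diol serves as well as the syn diol.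

3. Step 1 (direct C-prenylation). What may go wrong: competing O-alkylation and a second C-alkylation, which leave little mono-C-prenylated phenol. The fallback delivers the prenyl group by sigmatropic rearrangement; it sets out from 1 and returns at 3. Aldehyde 1 is etherified with trifluoroacetate 5 under the conditions of step 2 to give the propargyl ether F10. Semihydrogenation (H2, Pd/CaCO3 poisoned with Pb(OAc)2, quinoline, EtOAc) gives the 1,1-dimethylallyl ether F11. Aromatic Claisen rearrangement (N,N-diethylaniline, 130 °C) moves the allyl unit with allylic inversion to the ortho carbon and gives 3.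

**Further compounds**

F1 | step 7 | 1-[2-hydroxy-4-(methoxymethoxy)phenyl]ethanone | CC(=O)c1ccc(OCOC)cc1O
F2 | step 7 | (E)-3-[2,2-dimethyl-8-(3-methylbut-2-en-1-yl)-2H-chromen-6-yl]-1-[2-hydroxy-4-(methoxymethoxy)phenyl]prop-2-en-1-one | CC(C)=CCc1cc(/C=C/C(=O)c2ccc(OCOC)cc2O)cc2c1OC(C)(C)C=C2
F3 | step 7 | racemic 2-[2,2-dimethyl-8-(3-methylbut-2-en-1-yl)-2H-chromen-6-yl]-7-(methoxymethoxy)-2,3-dihydro-4H-chromen-4-one | CC(C)=CCc1cc(C2CC(=O)c3ccc(OCOC)cc3O2)cc2c1OC(C)(C)C=C2
F4 | step 7 | (2R)-2-[2,2-dimethyl-8-(3-methylbut-2-en-1-yl)-2H-chromen-6-yl]-7-(methoxymethoxy)-2,3-dihydro-4H-chromen-4-one | CC(C)=CCc1cc([C@H]2CC(=O)c3ccc(OCOC)cc3O2)cc2c1OC(C)(C)C=C2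
F5 | step 7 | (2S,4S)-2-[2,2-dimethyl-8-(3-methylbut-2-en-1-yl)-2H-chromen-6-yl]-7-(methoxymethoxy)-3,4-dihydro-2H-chromen-4-ol | CC(C)=CCc1cc([C@@H]2C[C@H](O)c3ccc(OCOC)cc3O2)cc2c1OC(C)(C)C=C2
F6 | step 5 | racemic 1-[2-bromo-4-(triisopropylsilyloxy)phenyl]-3-[2,2-dimethyl-8-(3-methylbut-2-en-1-yl)-2H-chromen-6-yl]-3-hydroxypropan-1-one | CC(C)=CCc1cc(C(O)CC(=O)c2ccc(O[Si](C(C)C)(C(C)C)C(C)C)cc2Br)cc2c1OC(C)(C)C=C2
F7 | step 5 | 1-[2-bromo-4-(triisopropylsilyloxy)phenyl]-3-[2,2-dimethyl-8-(3-methylbut-2-en-1-yl)-2H-chromen-6-yl]propane-1,3-dione | CC(C)=CCc1cc(C(=O)CC(=O)c2ccc(O[Si](C(C)C)(C(C)C)C(C)C)cc2Br)cc2c1OC(C)(C)C=C2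
F8 | step 5 | (1R,3R)-1-[2-bromo-4-(triisopropylsilyloxy)phenyl]-3-[2,2-dimethyl-8-(3-methylbut-2-en-1-yl)-2H-chromen-6-yl]propane-1,3-diol | CC(C)=CCc1cc([C@H](O)C[C@@H](O)c2ccc(O[Si](C(C)C)(C(C)C)C(C)C)cc2Br)cc2c1OC(C)(C)C=C2
F9 | step 5 | (2R,4R)-2-[2,2-dimethyl-8-(3-methylbut-2-en-1-yl)-2H-chromen-6-yl]-7-(triisopropylsilyloxy)-3,4-dihydro-2H-chromen-4-ol | CC(C)=CCc1cc([C@H]2C[C@@H](O)c3ccc(O[Si](C(C)C)(C(C)C)C(C)C)cc3O2)cc2c1OC(C)(C)C=C2
F10 | step 1 | 4-[(2-methylbut-3-yn-2-yl)oxy]benzaldehyde | O=Cc1ccc(OC(C)(C)C#C)cc1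
F11 | step 1 | 4-[(2-methylbut-3-en-2-yl)oxy]benzaldehyde | O=Cc1ccc(OC(C)(C)C=C)cc1
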